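**Retrosynthetic overview**

1. C10–C11 bond: a copper-catalysed enantioselective SN2′ alkenylation joins a (Z)-allylic phosphate (ring A plus four chain carbons) with an (E)-alkenylaluminium made from a C16 alkyne. This one step sets the quaternary centre, the vinyl group and the (E)-alkene.
2. The phosphate comes from a B-alkyl Suzuki coupling of a vinyl-substituted ring A diene with (2Z)-3-iodobut-2-en-1-ol.
3. Ring A, the only ring, is never closed by cyclisation: it is the carbocycle of 3,4-dimethylanisole, dearomatised by Birch reduction (key step) and made chiral by enantioselective alkene isomerisation. Cuprate methylation, formylation and trans-selective conjugate vinylation complete it.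
4. The alkyne comes from (2E,6E)-farnesyl acetate by terminal SeO2 oxidation, copper-catalysed SN2′ methylation, asymmetric hydrogenation and aldehyde-to-alkyne conversion.

Assumption: compounds 1, 12 and 18 are bought; wherever a chiral ligand or catalyst is named, the enantiomer that gives the configuration shown in the SMILES is the one used.

**Route**

Step 1
Reactants: 1 3,4-dimethylanisole
Product: 3 3,4-dimethylcyclohex-3-en-1-one, via dienol ether 2 (not isolated)
Conditions: Li, liq. NH3, t-BuOH, THF, −78 → −33 °C; then (CO2H)2, THF/H2O, rt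
Reagents that add atoms: water (O)
Why: Birch reduction protonates the two ring positions that leave the C–OMe carbon and both methyl-bearing carbons unsaturated, and mild oxalic-acid hydrolysis of the enol ether gives the β,γ-enone without moving the tetrasubstituted alkene.

Step 2
Reactants: 3 3,4-dimethylcyclohex-3-en-1-one
Product: 4 (4S)-3,4-dimethylcyclohex-2-en-1-one
Conditions: cinchona-derived primary–tertiary diamine (9-amino-9-deoxy-epi-quinine type, 10 mol%), ClCH2CO2H (10 mol%), toluene, −25 °C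
Reagents that add atoms: none
Why: Enantioselective olefin isomerisation by iminium/dienamine catalysis, in which the chiral ammonium delivers the proton to one face of the dienamine γ-carbon and so sets the lone ring stereocentre as 4S.

Step 3
Reactants: 4 (4S)-3,4-dimethylcyclohex-2-en-1-one
Product: 6 (4S)-3,3,4-trimethylcyclohex-1-en-1-yl trifluoromethanesulfonate, via lithium enolate 5 (not isolated)
Conditions: Me2CuLi (from MeLi and CuBr·SMe2), Et2O, −20 °C; then PhNTf2, THF, −20 °C → rt
Reagents that add atoms: lithium dimethylcuprate ([Li+].C[Cu-]C); N-phenylbis(trifluoromethanesulfonimide) (O=S(=O)(N(c1ccccc1)S(=O)(=O)C(F)(F)F)C(F)(F)F)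
Why: Conjugate addition of the Gilman reagent creates the gem-dimethyl carbon and the regiodefined enolate is trapped on oxygen as the enol triflate (conjugate addition–enolate trapping), leaving the existing stereocentre untouched.

Step 4
Reactants: 6 (4S)-3,3,4-trimethylcyclohex-1-en-1-yl trifluoromethanesulfonate
Product: 7 (4S)-3,3,4-trimethylcyclohex-1-ene-1-carbaldehyde
Conditions: Pd(PPh3)4 (3 mol%), CO (3 atm), Bu3SnH (slow addition), THF, 50 °C
Reagents that add atoms: carbon monoxide ([C-]#[O+])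
Why: Palladium-catalysed reductive carbonylation (formylation) of an enol triflate, in which CO inserts into the alkenyl–palladium bond and tin hydride delivers the formyl hydrogen.

Step 5
Reactants: 7 (4S)-3,3,4-trimethylcyclohex-1-ene-1-carbaldehyde
Product: 10 [(2R,4S)-2-ethenyl-3,3,4-trimethylcyclohexylidene]methyl trifluoromethanesulfonate, via silyl enol ether 8 (not isolated), via lithium enolate 9 (not isolated)
Conditions: CH2=CHMgBr, CuBr·SMe2 (10 mol%), Me3SiCl, DMPU, THF, −78 °C; evaporation; then MeLi, THF, 0 °C; then PhNTf2, −78 → 0 °C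
Reagents that add atoms: vinylmagnesium bromide (C=C[Mg]Br); N-phenylbis(trifluoromethanesulfonimide) (O=S(=O)(N(c1ccccc1)S(=O)(=O)C(F)(F)F)C(F)(F)F)
Why: Copper-catalysed, silyl-chloride-accelerated 1,4-addition of the vinyl Grignard reagent occurs by axial attack on the half-chair that keeps the C4 methyl equatorial, which places the vinyl group trans to that methyl, and the enolate is then O-triflated.

Step 6
Reactants: 10 [(2R,4S)-2-ethenyl-3,3,4-trimethylcyclohexylidene]methyl trifluoromethanesulfonate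
Product: 11 (1S,3S)-3-ethenyl-1,2,2-trimethyl-4-methylidenecyclohexane
Conditions: Pd(OAc)2 (3 mol%), PPh3 (6 mol%), HCO2H, Bu3N, DMF, 60 °C
Reagents that add atoms: none
Why: Palladium-catalysed formate hydrogenolysis of the enol triflate replaces OTf by H and so leaves the exocyclic methylidene in place.

Step 7
Reactants: 12 but-2-yn-1-ol
Product: 14 (2Z)-3-iodobut-2-en-1-ol, via cyclic alkenylaluminate 13 (not isolated)
Conditions: NaAlH2(OCH2CH2OMe)2, Et2O, 0 °C → rt; then I2, THF, −78 °C
Reagents that add atoms: iodine (II)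
Why: Alkoxide-directed trans-hydroalumination of the propargylic alcohol puts aluminium on the distal carbon inside a five-membered aluminate, and iodinolysis with retention gives the (Z)-iodoalkene.

Step 8
Reactants: 11 (1S,3S)-3-ethenyl-1,2,2-trimethyl-4-methylidenecyclohexane; 14 (2Z)-3-iodobut-2-en-1-ol
Product: 16 (2Z)-3-methyl-5-[(1S,3S)-2,2,3-trimethyl-6-methylidenecyclohexyl]pent-2-en-1-ol, via alkylborane 15 (not isolated)
Conditions: (Sia)2BH (from BH3·THF and 2-methylbut-2-ene), THF, 0 °C; then 14, PdCl2(dppf) (5 mol%), 3 M aq. NaOH, THF, 60 °C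
Reagents that add atoms: none
Why: The bulky dialkylborane hydroborates the monosubstituted vinyl group (anti-Markovnikov) in preference to the 1,1-disubstituted methylidene, and the B-alkyl Suzuki–Miyaura coupling keeps the geometry of the iodoalkene.

Step 9
Reactants: 16 (2Z)-3-methyl-5-[(1S,3S)-2,2,3-trimethyl-6-methylidenecyclohexyl]pent-2-en-1-ol
Product: 17 diethyl (2Z)-3-methyl-5-[(1S,3S)-2,2,3-trimethyl-6-methylidenecyclohexyl]pent-2-en-1-yl phosphate
Conditions: (EtO)2P(O)Cl, Et3N, DMAP (cat.), CH2Cl2, 0 °C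
Reagents that add atoms: diethyl chlorophosphate (CCOP(=O)(Cl)OCC)
Why: O-Phosphorylation of the primary allylic alcohol installs the leaving group needed for copper-catalysed allylic substitution.

Step 10
Reactants: 18 (2E,6E)-farnesyl acetate
Product: 19 (2E,6E,10E)-12-hydroxy-3,7,11-trimethyldodeca-2,6,10-trien-1-yl acetate
Conditions: SeO2 (0.1 equiv), t-BuOOH, salicylic acid (0.1 equiv), CH2Cl2, 0 °C → rt
Reagents that add atoms: tert-butyl hydroperoxide (CC(C)(C)OO)
Why: SeO2-catalysed allylic oxidation (ene reaction then [2,3]-sigmatropic shift) is selective for the (E)-methyl group of the terminal, most electron-rich trisubstituted alkene.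

Step 11
Reactants: 19 (2E,6E,10E)-12-hydroxy-3,7,11-trimethyldodeca-2,6,10-trien-1-yl acetate
Product: 20 (2E,6E,10E)-12-chloro-3,7,11-trimethyldodeca-2,6,10-trien-1-yl acetate
Conditions: NCS, Me2S, CH2Cl2, −20 → 0 °C
Reagents that add atoms: N-chlorosuccinimide (O=C1CCC(=O)N1Cl)
Why: Corey–Kim chlorination turns the allylic alcohol into the primary chloride by SN2 displacement of the alkoxysulfonium group, without allylic transposition or loss of alkene geometry.

Step 12
Reactants: 20 (2E,6E,10E)-12-chloro-3,7,11-trimethyldodeca-2,6,10-trien-1-yl acetate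
Product: 22 (2E,6E,10R)-3,7,10,11-tetramethyldodeca-2,6,11-trien-1-ol, via acetate 21 (not isolated)
Conditions: MeMgBr (slow addition), copper thiophene-2-carboxylate Cu(O2CC4H3S) (3 mol%), chiral phosphoramidite ligand (3.3 mol%), CH2Cl2, −78 °C; then K2CO3, MeOH, rt
Reagents that add atoms: methylmagnesium bromide (C[Mg]Br)
Why: Copper-catalysed asymmetric allylic alkylation delivers methyl in the SN2′ sense to one face of the trisubstituted alkene under ligand control, which creates the 10R methine beside the new 1,1-disubstituted alkene, and methanolysis then removes the acetate.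

Step 13
Reactants: 22 (2E,6E,10R)-3,7,10,11-tetramethyldodeca-2,6,11-trien-1-ol
Product: 23 (3S,6E,10R)-3,7,10,11-tetramethyldodeca-6,11-dien-1-ol
Conditions: Ru(OAc)2[(R)-BINAP] (0.5 mol%), H2 (30 atm), MeOH, 20 °C
Reagents that add atoms: none
Why: Hydroxyl-directed Noyori asymmetric hydrogenation reduces only the allylic-alcohol double bond, and the (R)-ligand on the (2E)-alcohol gives the 3S centre in the same sense as geraniol to (S)-citronellol.

Step 14
Reactants: 23 (3S,6E,10R)-3,7,10,11-tetramethyldodeca-6,11-dien-1-ol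
Product: 24 (3S,6E,10R)-3,7,10,11-tetramethyldodeca-6,11-dienal
Conditions: TEMPO (10 mol%), PhI(OAc)2, CH2Cl2, rt
Reagents that add atoms: none
Why: Oxoammonium-catalysed (TEMPO) oxidation stops at the aldehyde and touches neither the alkenes nor the β-stereocentre.

Step 15
Reactants: 24 (3S,6E,10R)-3,7,10,11-tetramethyldodeca-6,11-dienal
Product: 26 (3S,6E,10R)-3,7,10,11-tetramethyldodeca-6,11-dien-1-yne, via alkenyl nonaflate 25 (not isolated)
Conditions: C4F9SO2F, P2-Et phosphazene base, DMF, −20 °C → rt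
Reagents that add atoms: none
Why: One-pot enolate O-nonaflation followed by base-induced β-elimination of nonaflate turns the enolisable aldehyde into the terminal alkyne with the same carbon count and an untouched propargylic stereocentre.

Step 16
Reactants: 26 (3S,6E,10R)-3,7,10,11-tetramethyldodeca-6,11-dien-1-yne; 17 diethyl (2Z)-3-methyl-5-[(1S,3S)-2,2,3-trimethyl-6-methylidenecyclohexyl]pent-2-en-1-yl phosphate
Product: 28 CNP0186101.1, via alkenylaluminium 27 (not isolated)
Conditions: i-Bu2AlH, hexanes, 55 °C; then 17, CuCl2·2H2O (2.5 mol%), chiral sulfonate-bearing imidazolinium salt (NHC precursor, 2.5 mol%), THF, −15 °C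
Reagents that add atoms: none
Why: syn-Hydroalumination gives the (E)-alkenylaluminium, and NHC–copper-catalysed enantioselective allylic substitution transfers the alkenyl group in the SN2′ sense to the methyl-bearing alkene carbon, which forms the S quaternary centre, the vinyl group and the (E)-alkene under catalyst control.

**Compound list**

1 | 3,4-dimethylanisole (4-methoxy-1,2-dimethylbenzene) | COc1ccc(C)c(C)c1 | starting material
2 | 1-methoxy-4,5-dimethylcyclohexa-1,4-diene | COC1=CCC(C)=C(C)C1 | intermediate (not isolated)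
3 | 3,4-dimethylcyclohex-3-en-1-one | O=C1CCC(C)=C(C)C1 | intermediate
4 | (4S)-3,4-dimethylcyclohex-2-en-1-one | O=C1C=C(C)[C@@H](C)CC1 | intermediate
5 | lithium (4S)-3,3,4-trimethylcyclohex-1-en-1-olate | [Li+].[O-]C1=CC(C)(C)[C@@H](C)CC1 | intermediate (not isolated)
6 | (4S)-3,3,4-trimethylcyclohex-1-en-1-yl trifluoromethanesulfonate | O=S(=O)(OC1=CC(C)(C)[C@@H](C)CC1)C(F)(F)F | intermediate
7 | (4S)-3,3,4-trimethylcyclohex-1-ene-1-carbaldehyde | O=CC1=CC(C)(C)[C@@H](C)CC1 | intermediate
8 | {[(2R,4S)-2-ethenyl-3,3,4-trimethylcyclohexylidene]methoxy}trimethylsilane (enol ether E/Z mixture; vinyl trans to the C4 methyl) | C=C[C@H]1C(=CO[Si](C)(C)C)CC[C@H](C)C1(C)C | intermediate (not isolated)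
9 | lithium [(2R,4S)-2-ethenyl-3,3,4-trimethylcyclohexylidene]methanolate | [Li+].C=C[C@H]1C(=C[O-])CC[C@H](C)C1(C)C | intermediate (not isolated)
10 | [(2R,4S)-2-ethenyl-3,3,4-trimethylcyclohexylidene]methyl trifluoromethanesulfonate (E/Z mixture) | C=C[C@H]1C(=COS(=O)(=O)C(F)(F)F)CC[C@H](C)C1(C)C | intermediate
11 | (1S,3S)-3-ethenyl-1,2,2-trimethyl-4-methylidenecyclohexane (vinyl trans to the C1 methyl) | C=C[C@H]1C(=C)CC[C@H](C)C1(C)C | intermediate
12 | but-2-yn-1-ol | CC#CCO | starting material
13 | sodium 2,2-bis(2-methoxyethoxy)-3-methyl-2,5-dihydro-1,2-oxaluminol-2-uide | [Na+].CC1=CCO[Al-]1(OCCOC)OCCOC | intermediate (not isolated)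
14 | (2Z)-3-iodobut-2-en-1-ol | C/C(I)=C/CO | intermediate
15 | bis(3-methylbutan-2-yl){2-[(1S,3S)-2,2,3-trimethyl-6-methylidenecyclohexyl]ethyl}borane | CC(C)C(C)B(CC[C@H]1C(=C)CC[C@H](C)C1(C)C)C(C)C(C)C | intermediate (not isolated)
16 | (2Z)-3-methyl-5-[(1S,3S)-2,2,3-trimethyl-6-methylidenecyclohexyl]pent-2-en-1-ol | C/C(CC[C@H]1C(=C)CC[C@H](C)C1(C)C)=C/CO | intermediate
17 | diethyl (2Z)-3-methyl-5-[(1S,3S)-2,2,3-trimethyl-6-methylidenecyclohexyl]pent-2-en-1-yl phosphate | CCOP(=O)(OCC)OC/C=C(/C)CC[C@H]1C(=C)CC[C@H](C)C1(C)C | intermediate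
18 | (2E,6E)-farnesyl acetate ((2E,6E)-3,7,11-trimethyldodeca-2,6,10-trien-1-yl acetate) | CC(=O)OC/C=C(\C)CC/C=C(\C)CCC=C(C)C | starting material
19 | (2E,6E,10E)-12-hydroxy-3,7,11-trimethyldodeca-2,6,10-trien-1-yl acetate | CC(=O)OC/C=C(\C)CC/C=C(\C)CC/C=C(\C)CO | intermediate
20 | (2E,6E,10E)-12-chloro-3,7,11-trimethyldodeca-2,6,10-trien-1-yl acetate | CC(=O)OC/C=C(\C)CC/C=C(\C)CC/C=C(\C)CCl | intermediate
21 | (2E,6E,10R)-3,7,10,11-tetramethyldodeca-2,6,11-trien-1-yl acetate | CC(=O)OC/C=C(\C)CC/C=C(\C)CC[C@@H](C)C(C)=C | intermediate (not isolated)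
22 | (2E,6E,10R)-3,7,10,11-tetramethyldodeca-2,6,11-trien-1-ol | OC/C=C(\C)CC/C=C(\C)CC[C@@H](C)C(C)=C | intermediate
23 | (3S,6E,10R)-3,7,10,11-tetramethyldodeca-6,11-dien-1-ol | OCC[C@@H](C)CC/C=C(\C)CC[C@@H](C)C(C)=C | intermediate
24 | (3S,6E,10R)-3,7,10,11-tetramethyldodeca-6,11-dienal | O=CC[C@@H](C)CC/C=C(\C)CC[C@@H](C)C(C)=C | intermediate
25 | (3S,6E,10R)-3,7,10,11-tetramethyldodeca-1,6,11-trien-1-yl nonafluorobutane-1-sulfonate (C1=C2 E/Z mixture) | FC(F)(F)C(F)(F)C(F)(F)C(F)(F)S(=O)(=O)OC=C[C@@H](C)CC/C=C(\C)CC[C@@H](C)C(C)=C | intermediate (not isolated)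
26 | (3S,6E,10R)-3,7,10,11-tetramethyldodeca-6,11-dien-1-yne | C#C[C@@H](C)CC/C=C(\C)CC[C@@H](C)C(C)=C | intermediate
27 | bis(2-methylpropyl)[(1E,3S,6E,10R)-3,7,10,11-tetramethyldodeca-1,6,11-trien-1-yl]alumane | CC(C)C[Al](CC(C)C)/C=C/[C@@H](C)CC/C=C(\C)CC[C@@H](C)C(C)=C | intermediate (not isolated)
28 | CNP0186101.1, (1S,3S)-1-[(3S,4E,6S,9E,13R)-3-ethenyl-3,6,10,13,14-pentamethylpentadeca-4,9,14-trien-1-yl]-2,2,3-trimethyl-6-methylidenecyclohexane | C=C[C@@](C)(/C=C/[C@@H](C)CC/C=C(\C)CC[C@@H](C)C(=C)C)CC[C@H]1C(=C)CC[C@H](C)C1(C)C | target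

**Step count and risks**

Total step count: 16 (steps 1–6, 8 and 9 build the ring A fragment; step 7 makes the iodide; steps 10–15 build the alkyne; step 16 joins them).
Longest linear sequence: 9 steps (1, 2, 3, 4, 5, 6, 8, 9, 16).

The three steps most likely to fail:

Step 16. The alkenyl transfer to a γ,γ-dialkyl (Z)-allylic phosphate with two large partners may give poor SN2′/SN2 ratio or poor selectivity at the quaternary centre. The fallback sets out from 16 and 24 and comes back to the route at 28. Alcohol 16 is converted with CBr4/PPh3 into the bromide (1S,3S)-1-[(3Z)-5-bromo-3-methylpent-3-en-1-yl]-2,2,3-trimethyl-6-methylidenecyclohexane F9. A chromium-catalysed asymmetric Nozaki–Hiyama allylation of aldehyde 24 with F9 (CrCl2 10 mol%, chiral bis(oxazolinyl)carbazole ligand, Mn, Me3SiCl, then Bu4NF) bonds the γ-carbon of the allyl unit to the aldehyde through a closed transition state and gives the homoallylic alcohol (3S,6S,9E,13R)-3-ethenyl-3,6,10,13,14-pentamethyl-1-[(1S,3S)-2,2,3-trimethyl-6-methylidenecyclohexyl]pentadeca-9,14-dien-4-ol F10, whose quaternary centre is already in place and whose carbinol configuration is immaterial. Syn-dehydration of F10 with the Burgess reagent in toluene at 80 °C can only go towards the one neighbouring CH2 and gives the (E)-alkene of 28.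

Step 5. The β-carbon of enal 7 is neopentylic, so conjugate vinylation may be slow or give 1,2-addition, and O-triflation of an aldehyde enolate is less reliable than that of a ketone enolate. The fallback sets out from 6 and comes back to the route at 28. Pd(PPh3)4-catalysed Kumada coupling of 6 with Me3SiCH2MgCl gives the allylsilane trimethyl{[(4S)-3,3,4-trimethylcyclohex-1-en-1-yl]methyl}silane F1. TiCl4-promoted Hosomi–Sakurai conjugate addition of F1 to but-3-en-2-one (SE2′, axial attack trans to the ring methyl) gives in one step the methylidene ketone 4-[(1S,3S)-2,2,3-trimethyl-6-methylidenecyclohexyl]butan-2-one F2. Horner–Wadsworth–Emmons olefination with triethyl phosphonoacetate and NaH, followed by removal of the minor (Z)-isomer, gives ethyl (2E)-3-methyl-5-[(1S,3S)-2,2,3-trimethyl-6-methylidenecyclohexyl]pent-2-enoate F3. Reduction with i-Bu2AlH gives (2E)-3-methyl-5-[(1S,3S)-2,2,3-trimethyl-6-methylidenecyclohexyl]pent-2-en-1-ol F4, and (EtO)2P(O)Cl gives diethyl (2E)-3-methyl-5-[(1S,3S)-2,2,3-trimethyl-6-methylidenecyclohexyl]pent-2-en-1-yl phosphate F5. F5 takes the place of 17 under the conditions of step 16, with the enantiomeric NHC ligand because the alkene geometry is reversed, and gives 28.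

Step 12. SN2′ methylation with MeMgBr on an aliphatic 2-methylallyl chloride may give a mediocre γ/α ratio or ee. The fallback sets out from 19 and comes back to the route at 21. Sharpless asymmetric epoxidation of 19 (Ti(OiPr)4, L-(+)-diethyl tartrate, t-BuOOH, 4 Å sieves, CH2Cl2, −20 °C) gives (2E,6E)-9-[(2S,3S)-3-(hydroxymethyl)-3-methyloxiran-2-yl]-3,7-dimethylnona-2,6-dien-1-yl acetate F6. Me2CuLi at −40 °C opens the epoxide at its less substituted carbon with inversion and gives (2E,6E,10R,11R)-11,12-dihydroxy-3,7,10,11-tetramethyldodeca-2,6-dien-1-yl acetate F7. Thiocarbonyldiimidazole gives the cyclic thionocarbonate (2E,6E,10R)-3,7-dimethyl-10-[(4R)-4-methyl-2-sulfanylidene-1,3-dioxolan-4-yl]undeca-2,6-dien-1-yl acetate F8, and heating F8 in P(OMe)3 (Corey–Winter olefination) gives 21, which is methanolysed to 22 as in step 12.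

**Further compounds**

F1 | step 5 | trimethyl{[(4S)-3,3,4-trimethylcyclohex-1-en-1-yl]methyl}silane | C[Si](C)(C)CC1=CC(C)(C)[C@@H](C)CC1
F2 | step 5 | 4-[(1S,3S)-2,2,3-trimethyl-6-methylidenecyclohexyl]butan-2-one | CC(=O)CC[C@H]1C(=C)CC[C@H](C)C1(C)C
F3 | step 5 | ethyl (2E)-3-methyl-5-[(1S,3S)-2,2,3-trimethyl-6-methylidenecyclohexyl]pent-2-enoate | CCOC(=O)/C=C(\C)CC[C@H]1C(=C)CC[C@H](C)C1(C)C
F4 | step 5 | (2E)-3-methyl-5-[(1S,3S)-2,2,3-trimethyl-6-methylidenecyclohexyl]pent-2-en-1-ol | OC/C=C(\C)CC[C@H]1C(=C)CC[C@H](C)C1(C)C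
F5 | step 5 | diethyl (2E)-3-methyl-5-[(1S,3S)-2,2,3-trimethyl-6-methylidenecyclohexyl]pent-2-en-1-yl phosphate | CCOP(=O)(OCC)OC/C=C(\C)CC[C@H]1C(=C)CC[C@H](C)C1(C)C
F6 | step 12 | (2E,6E)-9-[(2S,3S)-3-(hydroxymethyl)-3-methyloxiran-2-yl]-3,7-dimethylnona-2,6-dien-1-yl acetate | CC(=O)OC/C=C(\C)CC/C=C(\C)CC[C@@H]1O[C@@]1(C)CO
F7 | step 12 | (2E,6E,10R,11R)-11,12-dihydroxy-3,7,10,11-tetramethyldodeca-2,6-dien-1-yl acetate | CC(=O)OC/C=C(\C)CC/C=C(\C)CC[C@@H](C)[C@@](C)(O)CO
F8 | step 12 | (2E,6E,10R)-3,7-dimethyl-10-[(4R)-4-methyl-2-sulfanylidene-1,3-dioxolan-4-yl]undeca-2,6-dien-1-yl acetate | CC(=O)OC/C=C(\C)CC/C=C(\C)CC[C@@H](C)[C@]1(C)COC(=S)O1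
F9 | step 16 | (1S,3S)-1-[(3Z)-5-bromo-3-methylpent-3-en-1-yl]-2,2,3-trimethyl-6-methylidenecyclohexane | BrC/C=C(/C)CC[C@H]1C(=C)CC[C@H](C)C1(C)C
F10 | step 16 | (3S,6S,9E,13R)-3-ethenyl-3,6,10,13,14-pentamethyl-1-[(1S,3S)-2,2,3-trimethyl-6-methylidenecyclohexyl]pentadeca-9,14-dien-4-ol (C4 epimers) | C=C[C@](C)(CC[C@H]1C(=C)CC[C@H](C)C1(C)C)C(O)C[C@@H](C)CC/C=C(\C)CC[C@@H](C)C(C)=C
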